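(Readings and results were computed on assumed constants; scatter was added.)

The vessel is stirred at constant volume while X runs in over 12 h. I want G in the gamma flask at the asked times, and its readings stop at 20.0 h.

| setting | gamma | theta | flask |
|---|---|---|---|
| X | 0.60 M (fed, over 12 h) | 0.60 M (fed, over 12 h) | 0.60 M (fed, over 12 h) |
| L | 1.2 equiv | 1.2 equiv | 1.20 equiv |
| J | 18 mol% | 36 mol% | 18 mol% |
| remark | the very flask that is asked about, followed so far | run made earlier |  |
| time |  |  | 40 h |

| run | time / h | G / % |
|---|---|---|
| gamma | 1.00 | 0.8 |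
| gamma | 3.00 | 0.6 |
| gamma | 6.00 | 4.2 |
| gamma | 8.00 | 7.5 |
| gamma | 12.0 | 14.5 |
| gamma | 15.0 | 22.3 |
| gamma | 20.0 | 31.1 |
| theta | 2.50 | 0.6 |
| theta | 5.00 | 4.6 |
| theta | 6.00 | 7.7 |
| theta | 10.0 | 18.4 |
| theta | 12.0 | 25.3 |
| theta | 15.0 | 34.1 |

(each reading ± 0.5 percentage points)

- in percentages every species weighs as the X in it: one D counts as two
- the earlier runs were read with a standard deviation of 0.5 percentage points
- on the list of suspects stand: L + E -> Z; Q -> J + G; Z <-> Q; 2 Q -> D; X + J <-> E
- percentages count the whole charge, also what has not yet gone in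

1. amount of G in percent of the X charged, at 4.0 h, 12 h, 25 h and 40 h

Does twice the J give twice the pace? The proportional case is my zero: the same G in half the time. The theta flask reads 25.3% at 12.0 h, and by interpolation the gamma flask passes that amount at 16.7 h, so the two times stand at a ratio of 1.39. This clock factor, gamma's time over theta's time for the same G, is a reading, and it lies below the proportional 2.00.

What does it give early in the gamma flask? Dividing the asked times by the factor and interpolating in theta's readings, I reckon 1.20% at 4.0 h and 14.7% at 12 h.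

How far does it reach? Theta's last reading stands for gamma at 20.9 h, so for 25 h and 40 h I have no figure of my own.

The forecast gives 1.5%, 14.8%, 39% and 55%, and reads the shortfall as “Q being lost second order”. At 4.0 h my figure is lower than the forecast's.

The gamma flask gives 1.56%, 15.8%, 38.3% and 53.9%.

    L + E → Z (k = 0.0550 M⁻¹ min⁻¹)
    Q → J + G (k = 0.0230 min⁻¹)
    Z ⇌ Q (K = 0.290, k = 0.240 min⁻¹)
    2 Q → D (k = 0.250 M⁻¹ min⁻¹)
    X + J ⇌ E (K = 0.660 M⁻¹, k = 0.0470 M⁻¹ min⁻¹)

In the gamma flask at 40.0 h, Q goes on to J and G 13 times as fast as into D, the off-cycle form, yet D holds 43.9% of the catalyst charged. Interpolated between 20.0 h and 25 h, the gamma flask passes the amount of theta's last reading, 34.1%, at 22.1 h, which makes the clock factor, itself a reading, 1.47, less than 2.00.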